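**Plan**
- Cuts: both ring C–C(=O) bonds of the anhydride (ring CH–C=O and ring CH2–C=O) lead back to a terminal oxirane plus two CO. The enal C=C is cut by a Horner–Wadsworth–Emmons (HWE) disconnection into an α-homofarnesyl phosphonoacetate and a C5 epoxy aldehyde. The aldehyde comes from (R,R)-2,2'-bioxirane plus a vinyl unit, and homofarnesyl comes from farnesyl bromide plus one carbon.
- Enabling feature: the ring atoms O, CH2 and CH of the 2,5-dioxooxolane are the three atoms of an oxirane with one CO inserted into each C–O bond. Strain release of the oxirane, then of the oxetan-2-one, drives a three-component union (epoxide + 2 CO) in one flask.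
- Forward order: the chain is joined first (C5 aldehyde + C18 phosphonate give the C23 enoate). The enal is held at the allylic alcohol level and both oxygens are masked as TES ethers. The only ring of the target then arises as oxirane, then oxetanone, then anhydride, and the helpers come off in the last two steps.
- Stereochemistry: both sp3 centres come from D-threitol through the C2-symmetric bis-epoxide. The carbinol carbon is never touched. The ring CH is the remaining oxirane carbon, retained in the first CO insertion and inverted once in the second. The two chain E-olefins are bought with farnesyl bromide, and the enal E geometry comes from the HWE step.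

Key step: step 12

Assumption: the three starting materials are bought as the single isomers named, and the free β-hydroxy anhydride is taken to persist under neutral anhydrous conditions, because its isomerisation to the γ-lactone acid must pass a strained dioxabicyclo[2.2.1]heptane intermediate.

**Step 1**
Reactants: 1 (+)-1,4-di-O-tosyl-2,3-O-isopropylidene-D-threitol
Product: 2 1,4-di-O-tosyl-D-threitol
Conditions: TsOH·H2O (cat.), EtOH/H2O, reflux
Reagents that add atoms: none
Why: Acid-catalysed acetal hydrolysis frees the 2,3-diol without touching the primary sulfonates or either stereocentre.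

**Step 2**
Reactants: 2 1,4-di-O-tosyl-D-threitol
Product: 3 (2R,2'R)-2,2'-bioxirane
Conditions: KOH, H2O/Et2O, rt
Reagents that add atoms: none
Why: Double intramolecular Williamson closure (3-exo-tet), in which each secondary alkoxide displaces the neighbouring primary tosylate, breaks no bond to a stereocentre and so carries the (R,R) configuration into the C2-symmetric bis-epoxide.

**Step 3**
Reactants: 3 (2R,2'R)-2,2'-bioxirane
Product: 4 (1R)-1-[(2R)-oxiran-2-yl]but-3-en-1-ol
Conditions: CH2=CHMgBr (0.4 equiv; 3 in excess, recovered by distillation), CuI (5 mol%), THF, −40 °C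
Reagents that add atoms: vinylmagnesium bromide, C=C[Mg]Br
Why: Copper-catalysed SN2 opening of an epoxide by a Grignard reagent at the unsubstituted carbon; the two oxiranes of 3 are homotopic, so one epoxy alcohol should result, the excess of 3 holds back a second opening, and both stereocentres stay untouched.

**Step 4**
Reactants: 4 (1R)-1-[(2R)-oxiran-2-yl]but-3-en-1-ol
Product: 5 triethyl{[(1R)-1-[(2R)-oxiran-2-yl]but-3-en-1-yl]oxy}silane
Conditions: Et3SiCl, imidazole, CH2Cl2, 0 °C
Reagents that add atoms: chlorotriethylsilane, CC[Si](Cl)(CC)CC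
Why: Standard silylation masks the hydroxyl, which would otherwise acylate on the later lactone and anhydride, with a group that leaves under brief buffered HF.

**Step 5**
Reactants: 5 triethyl{[(1R)-1-[(2R)-oxiran-2-yl]but-3-en-1-yl]oxy}silane
Product: 7 (3R)-3-[(2R)-oxiran-2-yl]-3-(triethylsilyloxy)propanal, via ozonide 6 (not isolated)
Conditions: O3, CH2Cl2, −78 °C; then PPh3, −78 °C → rt
Reagents that add atoms: ozone, [O-][O+]=O
Why: Ozonolysis with reductive work-up cleaves the only alkene to the aldehyde, while the silyl ether, the oxirane and both stereocentres are inert.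

**Step 6**
Reactants: 8 (2E,6E)-farnesyl bromide
Product: 9 (3E,7E)-homofarnesyl phenyl sulfide
Conditions: PhSMe, n-BuLi, DABCO, THF, 0 °C; then 8, −78 °C → rt
Reagents that add atoms: thioanisole, CSc1ccccc1
Why: SN2 alkylation of the sulfur-stabilised primary carbanion at the primary allylic bromide adds the one missing carbon without allylic transposition or loss of E geometry.

**Step 7**
Reactants: 9 (3E,7E)-homofarnesyl phenyl sulfide
Product: 11 (3E,7E)-1-iodo-4,8,12-trimethyltrideca-3,7,11-triene, via sulfonium iodide 10 (not isolated)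
Conditions: MeI (excess), NaI, DMF, 70 °C, dark
Reagents that add atoms: methyl iodide, CI
Why: S-methylation turns the sulfide into a sulfonium leaving group, which iodide displaces by SN2 at the primary carbon; the conditions are neutral and leave the three olefins alone.

**Step 8**
Reactants: 11 (3E,7E)-1-iodo-4,8,12-trimethyltrideca-3,7,11-triene; 12 triethyl phosphonoacetate
Product: 13 ethyl (5E,9E)-2-(diethoxyphosphoryl)-6,10,14-trimethylpentadeca-5,9,13-trienoate (racemic)
Conditions: NaH, DMF, 0 °C; then 11, 50 °C
Reagents that add atoms: none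
Why: Alkylation of the stabilised phosphonoacetate carbanion with a primary iodide; the new centre is racemic and is destroyed in step 9.

**Step 9**
Reactants: 13 ethyl (5E,9E)-2-(diethoxyphosphoryl)-6,10,14-trimethylpentadeca-5,9,13-trienoate; 7 (3R)-3-[(2R)-oxiran-2-yl]-3-(triethylsilyloxy)propanal
Product: 14 ethyl (2E,5R)-5-[(2R)-oxiran-2-yl]-5-(triethylsilyloxy)-2-[(3E,7E)-4,8,12-trimethyltrideca-3,7,11-trien-1-yl]pent-2-enoate
Conditions: NaH (slight deficit), THF, 0 °C; then 7, −20 °C → rt
Reagents that add atoms: none
Why: The HWE olefination of an α-alkyl phosphonoacetate should place the ester trans to the β-alkyl group and so give the (E)-trisubstituted enoate (any Z isomer is removed by chromatography), and the soft anion spares the oxirane and the silyl ether.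

**Step 10**
Reactants: 14 ethyl (2E,5R)-enoate
Product: 15 (2E,5R)-5-[(2R)-oxiran-2-yl]-5-(triethylsilyloxy)-2-[(3E,7E)-4,8,12-trimethyltrideca-3,7,11-trien-1-yl]pent-2-en-1-ol
Conditions: i-Bu2AlH (2.3 equiv), CH2Cl2, −78 °C
Reagents that add atoms: none
Why: 1,2-Reduction of the enoate by i-Bu2AlH at low temperature is faster than opening of the oxirane shielded by the silyloxy branch, and it brings the future aldehyde carbon to an oxidation level that tolerates the carbonylation.

**Step 11**
Reactants: 15 (2E,5R)-allylic alcohol
Product: 16 bis-TES epoxide (2R)-2-{(1R,3E,7E,11E)-1-(triethylsilyloxy)-4-[(triethylsilyloxy)methyl]-8,12,16-trimethylheptadeca-3,7,11,15-tetraen-1-yl}oxirane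
Conditions: Et3SiCl, imidazole, CH2Cl2, 0 °C
Reagents that add atoms: chlorotriethylsilane, CC[Si](Cl)(CC)CC
Why: Standard silylation removes the last protic group, so that nothing in the substrate can acylate on the lactone or anhydride formed next.

**Step 12**
Reactants: 16 bis-TES epoxide
Product: 18 bis-TES anhydride (3S)-3-{(1R,3E,7E,11E)-1-(triethylsilyloxy)-4-[(triethylsilyloxy)methyl]-8,12,16-trimethylheptadeca-3,7,11,15-tetraen-1-yl}oxolane-2,5-dione, via β-lactone 17 (not isolated)
Conditions: [(ClTPP)Al(THF)2][Co(CO)4] (5 mol%; ClTPP = meso-tetrakis(4-chlorophenyl)porphyrinato), CO (60 bar), 1,4-dioxane, 90 °C; vent, hexane, filter under N2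
Reagents that add atoms: carbon monoxide, [C-]#[O+]
Why: The aluminium porphyrin cation binds the oxirane oxygen of 16, [Co(CO)4]− opens the ring by SN2 attack at the unsubstituted CH2, CO inserts into the new C–Co bond, and the aluminium alkoxide closes oxetan-2-one 17 on the acylcobalt (4-exo-trig) with retention at the O-bearing carbon. In a second cycle the same ion pair activates 17, the cobaltate cleaves the alkyl C–O bond at the ring CH with inversion, migratory insertion of CO (retention) makes the CH–C(=O) bond, and the aluminium carboxylate closes the five-membered anhydride on the acylcobalt (5-exo-trig), so that release of oxirane and then oxetanone strain drives the union of one epoxide with two CO. The closest known reaction type is the catalytic one-pot double carbonylation of terminal epoxides, alkenyl- and silyloxy-substituted ones included, to succinic anhydrides with [Lewis acid]+[Co(CO)4]− ion pairs in 1,4-dioxane. The ring stereocentre is transferred rather than created: the (R)-oxirane carbon is inverted exactly once and becomes the (S)-ring carbon, while the (R)-carbinol carbon takes no part. The step needs attack at CH2 in the first cycle and at the sp3 C–O carbon (not the acyl carbon) in the second, which the steric bias of the branched oxirane and the soft carbon-philic cobaltate secure, and it needs a clean SN2 course, which the electron-withdrawing silyloxy neighbour secures by disfavouring ionisation. High CO pressure should outrun β-hydride elimination and ketone formation, the absence of H2 leaves the trisubstituted olefins alone, and heating is stopped once 17 is consumed to avoid epimerisation next to the carbonyl.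

**Step 13**
Reactants: 18 bis-TES anhydride
Product: 19 diol anhydride (3S)-3-[(1R,3E,7E,11E)-1-hydroxy-4-(hydroxymethyl)-8,12,16-trimethylheptadeca-3,7,11,15-tetraen-1-yl]oxolane-2,5-dione
Conditions: HF·pyridine, pyridine, THF, 0 °C; toluene, filtration through a silica pad (no aqueous work-up)
Reagents that add atoms: none
Why: Fluoride-driven Si–O cleavage under buffered water-free conditions neither hydrolyses nor enolises the anhydride; the E-olefin keeps the primary hydroxyl out of reach of the ring, and attack of the secondary hydroxyl on the distal carbonyl would need a strained bicyclic intermediate.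

**Step 14**
Reactants: 19 diol anhydride
Product: 20 target
Conditions: TEMPO (10 mol%), PhI(OAc)2 (1.1 equiv), dry CH2Cl2, rt; concentration and rapid chromatography
Reagents that add atoms: none
Why: The oxoammonium oxidation (TEMPO/PhI(OAc)2) is selective for the unhindered primary allylic alcohol over the secondary carbinol and runs without water or base, so the anhydride, the α-stereocentre and the olefin geometry persist, and lactol formation is barred by the E geometry.

**Compound list**
1 | (+)-1,4-di-O-tosyl-2,3-O-isopropylidene-D-threitol, (4R,5R) | CC1(C)O[C@H](COS(=O)(=O)c2ccc(C)cc2)[C@@H](COS(=O)(=O)c2ccc(C)cc2)O1 | starting material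
2 | 1,4-di-O-tosyl-D-threitol, (2R,3R) | Cc1ccc(cc1)S(=O)(=O)OC[C@@H](O)[C@H](O)COS(=O)(=O)c1ccc(C)cc1 | intermediate
3 | (2R,2'R)-2,2'-bioxirane | C1O[C@H]1[C@H]1CO1 | intermediate
4 | (1R)-1-[(2R)-oxiran-2-yl]but-3-en-1-ol | C=CC[C@@H](O)[C@H]1CO1 | intermediate
5 | TES ether of 4 | C=CC[C@@H](O[Si](CC)(CC)CC)[C@H]1CO1 | intermediate
6 | 1,2,4-trioxolane (ozonide) of 5, not isolated | C1OC(C[C@@H](O[Si](CC)(CC)CC)[C@H]2CO2)OO1 | intermediate
7 | (3R)-3-[(2R)-oxiran-2-yl]-3-(triethylsilyloxy)propanal | O=CC[C@@H](O[Si](CC)(CC)CC)[C@H]1CO1 | intermediate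
8 | (2E,6E)-farnesyl bromide | CC(C)=CCC/C(C)=C/CC/C(C)=C/CBr | starting material
9 | (3E,7E)-homofarnesyl phenyl sulfide | CC(C)=CCC/C(C)=C/CC/C(C)=C/CCSc1ccccc1 | intermediate
10 | methyl(phenyl)[(3E,7E)-homofarnesyl]sulfonium iodide, not isolated | CC(C)=CCC/C(C)=C/CC/C(C)=C/CC[S+](C)c1ccccc1.[I-] | intermediate
11 | (3E,7E)-1-iodo-4,8,12-trimethyltrideca-3,7,11-triene (homofarnesyl iodide) | CC(C)=CCC/C(C)=C/CC/C(C)=C/CCI | intermediate
12 | triethyl phosphonoacetate | CCOC(=O)CP(=O)(OCC)OCC | starting material
13 | ethyl (5E,9E)-2-(diethoxyphosphoryl)-6,10,14-trimethylpentadeca-5,9,13-trienoate, racemic | CC(C)=CCC/C(C)=C/CC/C(C)=C/CCC(C(=O)OCC)P(=O)(OCC)OCC | intermediate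
14 | (2E,5R)-enoate with (2R)-oxirane and secondary OTES | CC(C)=CCC/C(C)=C/CC/C(C)=C/CC/C(C(=O)OCC)=C\C[C@@H](O[Si](CC)(CC)CC)[C@H]1CO1 | intermediate
15 | (2E,5R)-allylic alcohol | CC(C)=CCC/C(C)=C/CC/C(C)=C/CC/C(CO)=C\C[C@@H](O[Si](CC)(CC)CC)[C@H]1CO1 | intermediate
16 | bis-TES epoxide, (R)-oxirane carbon, (R)-carbinol carbon | CC(C)=CCC/C(C)=C/CC/C(C)=C/CC/C(CO[Si](CC)(CC)CC)=C\C[C@@H](O[Si](CC)(CC)CC)[C@H]1CO1 | intermediate
17 | (4R)-4-substituted oxetan-2-one, (1R) side chain, not isolated | CC(C)=CCC/C(C)=C/CC/C(C)=C/CC/C(CO[Si](CC)(CC)CC)=C\C[C@@H](O[Si](CC)(CC)CC)[C@H]1CC(=O)O1 | intermediate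
18 | bis-TES anhydride, (3S) ring carbon, (1R) carbinol carbon | CC(C)=CCC/C(C)=C/CC/C(C)=C/CC/C(CO[Si](CC)(CC)CC)=C\C[C@@H](O[Si](CC)(CC)CC)[C@@H]1CC(=O)OC1=O | intermediate
19 | diol anhydride | CC(C)=CCC/C(C)=C/CC/C(C)=C/CC/C(CO)=C\C[C@@H](O)[C@@H]1CC(=O)OC1=O | intermediate
20 | (3S)-3-[(1R,3E,7E,11E)-4-formyl-1-hydroxy-8,12,16-trimethylheptadeca-3,7,11,15-tetraen-1-yl]oxolane-2,5-dione | CC(C)=CCC/C(C)=C/CC/C(C)=C/CC/C(C=O)=C\C[C@@H](O)[C@@H]1CC(=O)OC1=O | target

**Total steps:** 14. **Longest linear sequence:** 11 (steps 1–5 and 9–14, from 1).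

**Steps most likely to fail**

1. **Step 12.**
   - What may go wrong: the second insertion may stall after the first, because the cobaltate must attack a secondary carbon flanked by the silyloxy-bearing carbon. Competing processes are eliminative opening of the lactone to an unsaturated acid, Lewis-acid isomerisation of the oxirane to a ketone, and slow epimerisation next to the anhydride carbonyl on long heating.
   - Fallback (sets out from 16, comes back at 18): the succinate is built by an auxiliary-controlled aldol reaction and the ring is closed through a C–O bond. Both silyl ethers of 16 are removed with Bu4NF/AcOH in THF to give epoxy diol F1. Its hydroxy-oxirane unit is hydrolysed and cleaved in one pot by H5IO6 in THF/H2O to hydroxy aldehyde F2, and Et3SiCl/imidazole then gives silyloxy aldehyde F3. An Evans syn-aldol reaction (Bu2BOTf, Et3N, CH2Cl2, −78 °C) joins F3 to succinyl imide F4, which is made from mono-tert-butyl succinate and (S)-4-benzyl-1,3-oxazolidin-2-one with PivCl, Et3N and LiCl. This should give syn-aldol imide F5 with the (R)-carbinol and (S)-α-centre. Excess Et3SiOTf/2,6-lutidine silylates the hydroxyl and converts the tert-butyl ester into the silyl ester, giving silyl ester imide F6. LiOH/H2O2 removes the auxiliary and the silyl ester to give diacid F7, and DCC in CH2Cl2 dehydrates F7 to 18.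

2. **Step 13.**
   - What may go wrong: acyl transfer from the anhydride to a liberated hydroxyl (translactonisation or oligomer formation), or opening of the ring by fluoride, during the time needed to remove two silyl ethers of unequal lability.
   - Fallback (sets out from 18, comes back at 20, passing by 19 and step 14): DDQ in dry CH2Cl2 (0 °C → rt) oxidises the allylic silyl ether directly, by hydride abstraction from the allylic C–H and loss of the silyl group from the oxocarbenium ion. This gives the O-TES derivative of the target, F8, so that no free primary alcohol ever meets the anhydride. The single secondary TES ether is then removed as the very last operation by short exposure to Et3N·3HF in MeCN, followed by filtration through silica.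

3. **Step 9.**
   - What may go wrong: poor E/Z control with the long α-alkyl phosphonate and an unbranched aldehyde, and β-elimination of the silyloxy group from 7 under the basic conditions.
   - Fallback (sets out from 7 and 11, comes back at 14): geometry is fixed by a neutral halo-olefination, and the side chain is attached by cross-coupling. Wittig reaction of 7 with ethyl bromo(triphenyl-λ5-phosphanylidene)acetate in CH2Cl2 at rt should give (Z)-α-bromo enoate F9, with the ester trans to the chain. Iodide 11 is converted (t-BuLi, Et2O, −78 °C; then 9-methoxy-9-borabicyclo[3.3.1]nonane) into lithium borate F10. B-alkyl Suzuki–Miyaura coupling of F9 with F10 (PdCl2(dppf), K3PO4, DMF/THF, rt) proceeds with retention at the sp2 carbon to 14.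

**Further compounds**
F1 | step 12 | epoxy diol | CC(C)=CCC/C(C)=C/CC/C(C)=C/CC/C(CO)=C\C[C@@H](O)[C@H]1CO1
F2 | step 12 | (3E,7E,11E)-4-(hydroxymethyl)-8,12,16-trimethylheptadeca-3,7,11,15-tetraenal | CC(C)=CCC/C(C)=C/CC/C(C)=C/CC/C(CO)=C\CC=O
F3 | step 12 | TES ether of F2 | CC(C)=CCC/C(C)=C/CC/C(C)=C/CC/C(CO[Si](CC)(CC)CC)=C\CC=O
F4 | step 12 | tert-butyl 4-[(4S)-4-benzyl-2-oxo-1,3-oxazolidin-3-yl]-4-oxobutanoate | CC(C)(C)OC(=O)CCC(=O)N1[C@@H](Cc2ccccc2)COC1=O
F5 | step 12 | syn-aldol imide | CC(C)=CCC/C(C)=C/CC/C(C)=C/CC/C(CO[Si](CC)(CC)CC)=C\C[C@@H](O)[C@H](CC(=O)OC(C)(C)C)C(=O)N1[C@@H](Cc2ccccc2)COC1=O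
F6 | step 12 | O-TES aldol imide triethylsilyl ester | CC(C)=CCC/C(C)=C/CC/C(C)=C/CC/C(CO[Si](CC)(CC)CC)=C\C[C@@H](O[Si](CC)(CC)CC)[C@H](CC(=O)O[Si](CC)(CC)CC)C(=O)N1[C@@H](Cc2ccccc2)COC1=O
F7 | step 12 | bis-TES succinic diacid | CC(C)=CCC/C(C)=C/CC/C(C)=C/CC/C(CO[Si](CC)(CC)CC)=C\C[C@@H](O[Si](CC)(CC)CC)[C@H](CC(=O)O)C(=O)O
F8 | step 13 | O-TES derivative of the target | CC(C)=CCC/C(C)=C/CC/C(C)=C/CC/C(C=O)=C\C[C@@H](O[Si](CC)(CC)CC)[C@@H]1CC(=O)OC1=O
F9 | step 9 | ethyl (2Z,5R)-2-bromo-5-[(2R)-oxiran-2-yl]-5-(triethylsilyloxy)pent-2-enoate | Br/C(C(=O)OCC)=C\C[C@@H](O[Si](CC)(CC)CC)[C@H]1CO1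
F10 | step 9 | lithium B-homofarnesyl-B-methoxy-9-borabicyclo[3.3.1]nonanate | CC(C)=CCC/C(C)=C/CC/C(C)=C/CC[B-]1(OC)C2CCCC1CCC2.[Li+]
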